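## Retrosynthetic overview

1. Ring D (lactone on C3) is made last: C3–C18 by vinylogous Mannich addition of a 3-methyl-2-silyloxyfuran to the C3 iminium ion of a bicyclic lactam, then hydrogenation.
2. Rings B and A come from an ω-azido γ-keto ester: aza-Wittig closure (N4=C9a), hydride reduction (sets C9a), lactamisation (N4–C3).
3. C9a–C1: the C9a nitronate acts as an acyl-anion equivalent toward methyl acrylate, then a Nef reaction unveils the C9a ketone.
4. Ring C (lactone on C10): C11–C12 by addition of a Roche-type zinc/titanium homoenolate to the C11 aldehyde.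
5. Key bond C9–C10: amine-catalysed union of butanal with a nitroalkene used as an enolonium equivalent (sets C9 and C10). Ring order: C, then B, then A, then D.

Assumption: the SMILES is taken as drawn and numbered the usual Stemona way (C1–C3, N4, C5–C9, C9a; C10 carries ethyl; ring A = pyrrolidine, ring B = azepane, ring C = lactone C11–C14, ring D = lactone C18–C21), which gives 3S,9R,9aS,10R,11R,13S,18S,20S.

## Route

Step 1
Reactants: 1 6-chlorohex-1-ene
Product: 2 (E)-6-chloro-1-nitrohex-1-ene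
Conditions: AgNO2 (3 equiv), TEMPO (0.4 equiv), 4 Å MS, ClCH2CH2Cl, 70 °C
Reagents that add atoms: silver nitrite, [Ag+].[O-]N=O
Why: Radical nitration–dehydrogenation of a terminal alkene (NO2 radical adds to C1, TEMPO removes the C2 hydrogen) gives the (E)-nitroalkene, and the primary chloride, unlike a bromide, is not substituted by AgNO2.

Step 2
Reactants: 2 (E)-6-chloro-1-nitrohex-1-ene; 3 butanal
Product: 4 (2R,3R)-7-chloro-2-ethyl-3-(nitromethyl)heptanal
Conditions: 3 (3 equiv), (S)-2-[diphenyl(trimethylsilyloxy)methyl]pyrrolidine (10 mol%), 4-nitrophenol (10 mol%), toluene, 0 °C → rt; used crude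
Reagents that add atoms: none
Why: In this Hayashi-type enamine Michael addition the nitro group makes C9 electrophilic, so 2 serves as an enolonium (α-cation) equivalent of the later C9a carbonyl and joins C9 to C10, two natively nucleophilic carbons, while the (S)-catalyst shields one enamine face and the synclinal transition state gives the syn adduct, setting C10 (R) and C9 (R) in the same sense as its known (2R,3S)-phenyl adducts.

Step 3
Reactants: 4 (2R,3R)-7-chloro-2-ethyl-3-(nitromethyl)heptanal; 5 methyl (R)-3-bromo-2-methylpropanoate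
Product: 9 (3S,5R)-5-[(3R,4R)-8-chloro-4-(nitromethyl)octan-3-yl]-3-methyloxolan-2-one, via zinc homoenolate 6 (not isolated), via titanium homoenolate 7 (not isolated), via hydroxy ester 8 (not isolated)
Conditions: 5, Zn dust, LiCl, THF, 50 °C; ClTi(OiPr)3, −20 °C; then 4, −20 → 0 °C; aq. NH4Cl; then TsOH·H2O (cat.), CH2Cl2, rt
Reagents that add atoms: none
Why: Homoenolate addition of the mild, aldehyde-selective and nitro-tolerant titanium reagent proceeds under Felkin–Anh control (C9 branch as large group anti to the nucleophile, ethyl as medium) to set C11 (R), C13 (S) is carried in unchanged from 5, and acid closes ring C.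

Step 4
Reactants: 9 (3S,5R)-5-[(3R,4R)-8-chloro-4-(nitromethyl)octan-3-yl]-3-methyloxolan-2-one; 10 methyl acrylate
Product: 12 methyl (5R)-9-chloro-5-{(1R)-1-[(2R,4S)-4-methyl-5-oxooxolan-2-yl]propyl}-4-oxononanoate, via nitro ester 11 (not isolated)
Conditions: 10 (1.2 equiv), DBU (0.3 equiv), MeCN, 0 °C → rt; then DBU (1.0 equiv); then aq. TiCl3, NH4OAc (pH 5–6), THF, 0 °C → rt
Reagents that add atoms: water, O
Why: The nitronate of 9 is an acyl-anion equivalent for C9a, so a DBU-mediated Michael addition forms C9a–C1 and the McMurry variant of the Nef reaction then converts the secondary nitro group into the ketone under near-neutral conditions that spare lactone, ester, chloride and the C9 centre, the transient nitro-bearing centre being destroyed.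

Step 5
Reactants: 12 methyl (5R)-9-chloro-5-{(1R)-1-[(2R,4S)-4-methyl-5-oxooxolan-2-yl]propyl}-4-oxononanoate
Product: 13 methyl (5R)-9-azido-5-{(1R)-1-[(2R,4S)-4-methyl-5-oxooxolan-2-yl]propyl}-4-oxononanoate
Conditions: NaN3, NaI (cat.), DMF, 50 °C
Reagents that add atoms: sodium azide, [Na+].[N-]=[N+]=[N-]
Why: Finkelstein-assisted SN2 displacement of the primary chloride by the weakly basic azide ion leaves the ketone α-centre untouched.

Step 6
Reactants: 13 methyl (5R)-9-azido-5-{(1R)-1-[(2R,4S)-4-methyl-5-oxooxolan-2-yl]propyl}-4-oxononanoate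
Product: 17 (9R,9aS)-9-{(1R)-1-[(2R,4S)-4-methyl-5-oxooxolan-2-yl]propyl}octahydro-3H-pyrrolo[1,2-a]azepin-3-one, via iminophosphorane 14 (not isolated), via cyclic imine 15 (not isolated), via amino ester 16 (not isolated)
Conditions: PPh3, toluene, rt → 90 °C; then NaBH4, MeOH, −20 °C; then toluene, 80 °C
Reagents that add atoms: none
Why: Staudinger reduction and intramolecular aza-Wittig reaction close ring B as the seven-membered ketimine, hydride attacks it anti to the C9 side chain (held pseudoaxial by A1,2 strain) to set C9a (S, H9/H9a cis), and the amine then lactamises onto the methyl ester to close ring A.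

Step 7
Reactants: 18 3-methylfuran-2(5H)-one
Product: 19 3-methyl-2-[tri(propan-2-yl)silyloxy]furan
Conditions: iPr3SiOTf, Et3N, CH2Cl2, 0 °C
Reagents that add atoms: triisopropylsilyl trifluoromethanesulfonate, CC(C)[Si](OS(=O)(=O)C(F)(F)F)(C(C)C)C(C)C
Why: Soft enolisation and O-silylation of the butenolide gives the aromatic 2-silyloxyfuran.

Step 8
Reactants: 17 (9R,9aS)-9-{(1R)-1-[(2R,4S)-4-methyl-5-oxooxolan-2-yl]propyl}octahydro-3H-pyrrolo[1,2-a]azepin-3-one; 19 3-methyl-2-[tri(propan-2-yl)silyloxy]furan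
Product: 22 (5S)-3-methyl-5-[(3S,9R,9aS)-9-{(1R)-1-[(2R,4S)-4-methyl-5-oxooxolan-2-yl]propyl}octahydro-1H-pyrrolo[1,2-a]azepin-3-yl]furan-2(5H)-one, via silyl hemiaminal 20 (not isolated), via iminium ion 21 (not isolated)
Conditions: IrCl(CO)(PPh3)2 (2 mol%), (Me2HSi)2O, toluene, rt; then 19, 2-nitrobenzoic acid, MeCN, 0 °C → rt
Reagents that add atoms: none
Why: Lactam-selective Ir-catalysed hydrosilylation (the lactone is untouched), acid-induced iminium formation and a vinylogous Mannich reaction let the furan add to C3 from the convex face anti to the C9a–C9 bond (C3 S, H3/H9a trans) with the usual threo preference of silyloxyfuran additions to cyclic iminium ions (C18 S).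

Step 9
Reactants: 22 (5S)-3-methyl-5-[(3S,9R,9aS)-9-{(1R)-1-[(2R,4S)-4-methyl-5-oxooxolan-2-yl]propyl}octahydro-1H-pyrrolo[1,2-a]azepin-3-yl]furan-2(5H)-one
Product: 23 (3S,5S)-3-methyl-5-[(3S,9R,9aS)-9-{(1R)-1-[(2R,4S)-4-methyl-5-oxooxolan-2-yl]propyl}octahydro-1H-pyrrolo[1,2-a]azepin-3-yl]oxolan-2-one (CNP0135535.2)
Conditions: H2 (4 atm), 5% Rh/Al2O3, EtOAc, rt
Reagents that add atoms: none
Why: Heterogeneous hydrogenation delivers hydrogen to the butenolide face opposite the bulky C3 substituent, placing the C20 methyl cis to it (C20 S) and completing ring D.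

## Compound list

1 | 6-chlorohex-1-ene | C=CCCCCCl | starting material
2 | (E)-6-chloro-1-nitrohex-1-ene | [O-][N+](=O)/C=C/CCCCCl | intermediate
3 | butanal | CCCC=O | starting material
4 | (2R,3R)-7-chloro-2-ethyl-3-(nitromethyl)heptanal | CC[C@H]([C@@H](CCCCCl)C[N+](=O)[O-])C=O | intermediate
5 | methyl (R)-3-bromo-2-methylpropanoate | BrC[C@H](C)C(=O)OC | starting material
6 | [(2R)-3-methoxy-2-methyl-3-oxopropyl]zinc bromide | Br[Zn]C[C@H](C)C(=O)OC | intermediate (not isolated)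
7 | [(2R)-3-methoxy-2-methyl-3-oxopropyl]tri(propan-2-yloxy)titanium | COC(=O)[C@@H](C)C[Ti](OC(C)C)(OC(C)C)OC(C)C | intermediate (not isolated)
8 | methyl (2S,4R,5R,6R)-10-chloro-5-ethyl-4-hydroxy-2-methyl-6-(nitromethyl)decanoate | CC[C@H]([C@@H](CCCCCl)C[N+](=O)[O-])[C@H](O)C[C@H](C)C(=O)OC | intermediate (not isolated)
9 | (3S,5R)-5-[(3R,4R)-8-chloro-4-(nitromethyl)octan-3-yl]-3-methyloxolan-2-one | CC[C@H]([C@@H](CCCCCl)C[N+](=O)[O-])[C@H]1C[C@H](C)C(=O)O1 | intermediate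
10 | methyl acrylate | C=CC(=O)OC | starting material
11 | methyl (4RS,5R)-9-chloro-5-{(1R)-1-[(2R,4S)-4-methyl-5-oxooxolan-2-yl]propyl}-4-nitrononanoate (both C4 epimers) | CC[C@H]([C@@H](CCCCCl)C(CCC(=O)OC)[N+](=O)[O-])[C@H]1C[C@H](C)C(=O)O1 | intermediate (not isolated)
12 | methyl (5R)-9-chloro-5-{(1R)-1-[(2R,4S)-4-methyl-5-oxooxolan-2-yl]propyl}-4-oxononanoate | CC[C@H]([C@@H](CCCCCl)C(=O)CCC(=O)OC)[C@H]1C[C@H](C)C(=O)O1 | intermediate
13 | methyl (5R)-9-azido-5-{(1R)-1-[(2R,4S)-4-methyl-5-oxooxolan-2-yl]propyl}-4-oxononanoate | CC[C@H]([C@@H](CCCCN=[N+]=[N-])C(=O)CCC(=O)OC)[C@H]1C[C@H](C)C(=O)O1 | intermediate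
14 | methyl (5R)-5-{(1R)-1-[(2R,4S)-4-methyl-5-oxooxolan-2-yl]propyl}-4-oxo-9-[(triphenyl-λ5-phosphanylidene)amino]nonanoate | CC[C@H]([C@@H](CCCCN=P(c1ccccc1)(c1ccccc1)c1ccccc1)C(=O)CCC(=O)OC)[C@H]1C[C@H](C)C(=O)O1 | intermediate (not isolated)
15 | methyl 3-[(6R)-6-{(1R)-1-[(2R,4S)-4-methyl-5-oxooxolan-2-yl]propyl}-3,4,5,6-tetrahydro-2H-azepin-7-yl]propanoate | CC[C@H]([C@H]1CCCCN=C1CCC(=O)OC)[C@H]1C[C@H](C)C(=O)O1 | intermediate (not isolated)
16 | methyl 3-[(2S,3R)-3-{(1R)-1-[(2R,4S)-4-methyl-5-oxooxolan-2-yl]propyl}azepan-2-yl]propanoate | CC[C@H]([C@H]1CCCCN[C@H]1CCC(=O)OC)[C@H]1C[C@H](C)C(=O)O1 | intermediate (not isolated)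
17 | (9R,9aS)-9-{(1R)-1-[(2R,4S)-4-methyl-5-oxooxolan-2-yl]propyl}octahydro-3H-pyrrolo[1,2-a]azepin-3-one | CC[C@H]([C@H]1CCCCN2[C@H]1CCC2=O)[C@H]1C[C@H](C)C(=O)O1 | intermediate
18 | 3-methylfuran-2(5H)-one | CC1=CCOC1=O | starting material
19 | 3-methyl-2-[tri(propan-2-yl)silyloxy]furan | CC1=C(O[Si](C(C)C)(C(C)C)C(C)C)OC=C1 | intermediate
20 | (3RS,9R,9aS)-9-{(1R)-1-[(2R,4S)-4-methyl-5-oxooxolan-2-yl]propyl}-3-[(1,1,3,3-tetramethyldisiloxanyl)oxy]octahydro-1H-pyrrolo[1,2-a]azepine (both C3 epimers) | CC[C@H]([C@H]1CCCCN2[C@H]1CCC2O[Si](C)(C)O[SiH](C)C)[C@H]1C[C@H](C)C(=O)O1 | intermediate (not isolated)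
21 | (9R,9aS)-9-{(1R)-1-[(2R,4S)-4-methyl-5-oxooxolan-2-yl]propyl}-1,2,5,6,7,8,9,9a-octahydropyrrolo[1,2-a]azepin-4-ium | CC[C@H]([C@H]1CCCC[N+]2=CCC[C@@H]12)[C@H]1C[C@H](C)C(=O)O1 | intermediate (not isolated)
22 | (5S)-3-methyl-5-[(3S,9R,9aS)-9-{(1R)-1-[(2R,4S)-4-methyl-5-oxooxolan-2-yl]propyl}octahydro-1H-pyrrolo[1,2-a]azepin-3-yl]furan-2(5H)-one | CC[C@H]([C@H]1CCCCN2[C@H]1CC[C@H]2[C@@H]1C=C(C)C(=O)O1)[C@H]1C[C@H](C)C(=O)O1 | intermediate
23 | (3S,5S)-3-methyl-5-[(3S,9R,9aS)-9-{(1R)-1-[(2R,4S)-4-methyl-5-oxooxolan-2-yl]propyl}octahydro-1H-pyrrolo[1,2-a]azepin-3-yl]oxolan-2-one | CC[C@H]([C@H]1CCCCN2[C@H]1CC[C@H]2[C@@H]1C[C@H](C)C(=O)O1)[C@H]1C[C@H](C)C(=O)O1 | target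

## Step count

Total: 9 steps. Longest linear sequence: 8 steps (steps 1–6, 8, 9); step 7 is a one-step side branch.

## Steps most likely to fail, with fallbacks

**Step 3** (modest Felkin ratio at C11, or loss of the organometallic to the acidic nitro group). The fallback sets out from 4 and comes back at 8. Aldehyde 4 is oxidised (NaClO2, NaH2PO4, 2-methylbut-2-ene, tBuOH–H2O) to (2R,3R)-7-chloro-2-ethyl-3-(nitromethyl)heptanoic acid F1. Oxalyl chloride with catalytic DMF turns it into (2R,3R)-7-chloro-2-ethyl-3-(nitromethyl)heptanoyl chloride F2. Acylative Negishi coupling of F2 with zinc homoenolate 6 under Pd(PPh3)4 in THF gives methyl (2S,5R,6R)-10-chloro-5-ethyl-2-methyl-6-(nitromethyl)-4-oxodecanoate F3. A catalyst-controlled Corey–Bakshi–Shibata reduction ((S)-2-methyl-CBS-oxazaborolidine, catecholborane, toluene, −78 °C) then sets C11 (R) independently of the substrate bias and gives hydroxy ester 8, which is lactonised to 9 as in step 3.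

**Step 6** (sluggish seven-membered aza-Wittig closure, or C9 epimerisation through imine–enamine tautomerism). The fallback sets out from 11, isolated after the Michael addition of step 4 before the TiCl3 treatment, and comes back at 16. The nitro group is reduced only as far as the oxime (SnCl2·2H2O, PhSH, Et3N, MeCN), giving methyl (5R)-9-chloro-4-(hydroxyimino)-5-{(1R)-1-[(2R,4S)-4-methyl-5-oxooxolan-2-yl]propyl}nonanoate F4. NaI (cat.) and NaHCO3 in MeCN at 80 °C close ring B by N-alkylation of the oxime to the cyclic ketonitrone (6R)-7-(3-methoxy-3-oxopropyl)-6-{(1R)-1-[(2R,4S)-4-methyl-5-oxooxolan-2-yl]propyl}-3,4,5,6-tetrahydro-2H-azepine 1-oxide F5. This nitrone cannot tautomerise to an enamine, and it keeps the nitro nitrogen as N4. NaBH4 in MeOH at 0 °C adds anti to the C9 side chain to give methyl 3-[(2S,3R)-1-hydroxy-3-{(1R)-1-[(2R,4S)-4-methyl-5-oxooxolan-2-yl]propyl}azepan-2-yl]propanoate F6. Zn in AcOH cleaves the N–O bond to amino ester 16, which lactamises to 17 as in step 6. This variant needs no Nef reaction, azide or aza-Wittig step.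

**Step 8** (low threo/erythro or facial selectivity in the vinylogous Mannich addition). The fallback sets out from 17 and comes back at 23. After the same IrCl(CO)(PPh3)2/(Me2HSi)2O activation, CH2=CHMgBr is added at −78 °C, where the iminium ion reacts faster than the lactone. Attack anti to C9 gives (3S,5R)-5-{(1R)-1-[(3S,9R,9aS)-3-ethenyloctahydro-1H-pyrrolo[1,2-a]azepin-9-yl]propyl}-3-methyloxolan-2-one F7. Ozonolysis of its trifluoroacetate salt (O3, CH2Cl2–MeOH, −78 °C; Me2S) gives (3S,9R,9aS)-9-{(1R)-1-[(2R,4S)-4-methyl-5-oxooxolan-2-yl]propyl}octahydro-1H-pyrrolo[1,2-a]azepine-3-carbaldehyde F8, which is used at once. Zinc homoenolate 6 with MgBr2·OEt2 adds under Cram-chelate control through N4 to give the threo product methyl (2S,4S)-4-hydroxy-2-methyl-4-[(3S,9R,9aS)-9-{(1R)-1-[(2R,4S)-4-methyl-5-oxooxolan-2-yl]propyl}octahydro-1H-pyrrolo[1,2-a]azepin-3-yl]butanoate F9. F9 lactonises (TsOH, CH2Cl2) directly to 23, so C20 comes from 5 and no hydrogenation is needed.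

## Further compounds

F1 | step 3 | (2R,3R)-7-chloro-2-ethyl-3-(nitromethyl)heptanoic acid | CC[C@H]([C@@H](CCCCCl)C[N+](=O)[O-])C(=O)O
F2 | step 3 | (2R,3R)-7-chloro-2-ethyl-3-(nitromethyl)heptanoyl chloride | CC[C@H]([C@@H](CCCCCl)C[N+](=O)[O-])C(=O)Cl
F3 | step 3 | methyl (2S,5R,6R)-10-chloro-5-ethyl-2-methyl-6-(nitromethyl)-4-oxodecanoate | CC[C@H]([C@@H](CCCCCl)C[N+](=O)[O-])C(=O)C[C@H](C)C(=O)OC
F4 | step 6 | methyl (5R)-9-chloro-4-(hydroxyimino)-5-{(1R)-1-[(2R,4S)-4-methyl-5-oxooxolan-2-yl]propyl}nonanoate | CC[C@H]([C@@H](CCCCCl)C(=NO)CCC(=O)OC)[C@H]1C[C@H](C)C(=O)O1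
F5 | step 6 | (6R)-7-(3-methoxy-3-oxopropyl)-6-{(1R)-1-[(2R,4S)-4-methyl-5-oxooxolan-2-yl]propyl}-3,4,5,6-tetrahydro-2H-azepine 1-oxide | CC[C@H]([C@H]1CCCC[N+]([O-])=C1CCC(=O)OC)[C@H]1C[C@H](C)C(=O)O1
F6 | step 6 | methyl 3-[(2S,3R)-1-hydroxy-3-{(1R)-1-[(2R,4S)-4-methyl-5-oxooxolan-2-yl]propyl}azepan-2-yl]propanoate | CC[C@H]([C@H]1CCCCN(O)[C@H]1CCC(=O)OC)[C@H]1C[C@H](C)C(=O)O1
F7 | step 8 | (3S,5R)-5-{(1R)-1-[(3S,9R,9aS)-3-ethenyloctahydro-1H-pyrrolo[1,2-a]azepin-9-yl]propyl}-3-methyloxolan-2-one | CC[C@H]([C@H]1CCCCN2[C@H]1CC[C@H]2C=C)[C@H]1C[C@H](C)C(=O)O1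
F8 | step 8 | (3S,9R,9aS)-9-{(1R)-1-[(2R,4S)-4-methyl-5-oxooxolan-2-yl]propyl}octahydro-1H-pyrrolo[1,2-a]azepine-3-carbaldehyde | CC[C@H]([C@H]1CCCCN2[C@H]1CC[C@H]2C=O)[C@H]1C[C@H](C)C(=O)O1
F9 | step 8 | methyl (2S,4S)-4-hydroxy-2-methyl-4-[(3S,9R,9aS)-9-{(1R)-1-[(2R,4S)-4-methyl-5-oxooxolan-2-yl]propyl}octahydro-1H-pyrrolo[1,2-a]azepin-3-yl]butanoate | CC[C@H]([C@H]1CCCCN2[C@H]1CC[C@H]2[C@@H](O)C[C@H](C)C(=O)OC)[C@H]1C[C@H](C)C(=O)O1
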